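**Retrosynthetic overview**

1. Target 23 ⇐ 22 by removal of three phenolic benzyl ethers.
2. 22 ⇐ three-component conjunctive coupling of aryl bromide 15, (Z)-alkenyl boronate 18 and the aryllithium from 4: a 1,2-aryl shift from boron to carbon forms both aryl–C bonds of the side chain and both of its stereocentres, then C–B → C–OH.
3. 15 ⇐ trans-selective enolate benzylation of (R)-lactone 13 with benzyl bromide 7.
4. 13 ⇐ enantioselective Baeyer–Villiger ring expansion of prochiral cyclobutanone 12 ⇐ Negishi coupling of dihalide 9 with 3-(bromomethyl)cyclobutanone 10.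
5. Ring order: the three arene rings are carried in from catechol (via guaiacol 2 and 4-iodoguaiacol 3); the lactone is the only ring made (step 9), before the side chain is attached.

Assumption: the configuration is read from the SMILES as lactone (3R,4R) and side chain (1R,2R); for the two catalyst-controlled steps (9 and 12) the ligand enantiomer required is the one that gives the drawn sense; the one named in step 12 is taken to do so and would be exchanged for its antipode if a model run shows the opposite.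

**Route**

Step 1
Reactants: 1 catechol
Product: 2 2-methoxyphenol (guaiacol)
Conditions: MeI (1.0 equiv), K2CO3 (1.0 equiv), acetone, reflux
Reagents that add atoms: iodomethane, CI
Why: Williamson mono-O-methylation of the symmetrical diphenol with one equivalent of electrophile; veratrole and unreacted catechol are removed by base extraction and distillation.

Step 2
Reactants: 2 2-methoxyphenol
Product: 3 4-iodo-2-methoxyphenol
Conditions: NIS, TFA (cat.), MeCN, 0 °C → rt
Reagents that add atoms: N-iodosuccinimide, O=C1CCC(=O)N1I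
Why: Electrophilic aromatic iodination goes para to the free OH, the stronger donor and the less hindered site.

Step 3
Reactants: 3 4-iodo-2-methoxyphenol
Product: 4 1-(benzyloxy)-4-iodo-2-methoxybenzene
Conditions: BnBr, K2CO3, DMF, rt
Reagents that add atoms: benzyl bromide, BrCc1ccccc1
Why: Williamson etherification protects the phenol for the organometallic steps.

Step 4
Reactants: 4 1-(benzyloxy)-4-iodo-2-methoxybenzene
Product: 6 [4-(benzyloxy)-3-methoxyphenyl]methanol, via arylmagnesium chloride 5 (not isolated)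
Conditions: i-PrMgCl·LiCl, THF, 0 °C → rt; (CH2O)n, rt; aq. NH4Cl
Reagents that add atoms: paraformaldehyde (formaldehyde), C=O
Why: Iodine–magnesium exchange followed by Grignard addition to formaldehyde gives the benzylic alcohol in one operation.

Step 5
Reactants: 6 [4-(benzyloxy)-3-methoxyphenyl]methanol
Product: 7 1-(benzyloxy)-4-(bromomethyl)-2-methoxybenzene
Conditions: PBr3, Et2O, 0 °C
Reagents that add atoms: phosphorus tribromide, BrP(Br)Br
Why: Standard conversion of an electron-rich benzylic alcohol into the bromide; used without storage.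

Step 6
Reactants: 3 4-iodo-2-methoxyphenol
Product: 8 2-bromo-4-iodo-6-methoxyphenol
Conditions: NBS, i-Pr2NH (cat.), CH2Cl2, 0 °C
Reagents that add atoms: N-bromosuccinimide, O=C1CCC(=O)N1Br
Why: Amine-mediated electrophilic bromination is delivered ortho to the free phenol, the para position being blocked by iodine.

Step 7
Reactants: 8 2-bromo-4-iodo-6-methoxyphenol
Product: 9 2-(benzyloxy)-1-bromo-5-iodo-3-methoxybenzene
Conditions: BnBr, K2CO3, DMF, 50 °C
Reagents that add atoms: benzyl bromide, BrCc1ccccc1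
Why: Williamson etherification of the hindered phenol gives the dihalide hub with two sites of different reactivity (C–I before C–Br).

Step 8
Reactants: 9 2-(benzyloxy)-1-bromo-5-iodo-3-methoxybenzene; 10 3-(bromomethyl)cyclobutan-1-one
Product: 12 3-{[4-(benzyloxy)-3-bromo-5-methoxyphenyl]methyl}cyclobutan-1-one, via alkylzinc bromide 11 (not isolated)
Conditions: 10, Zn, LiCl, THF, 40 °C; then 9, Pd(dppf)Cl2 (3 mol%), THF, 40 °C
Reagents that add atoms: none
Why: Negishi sp3–sp2 coupling; the ketone-tolerant alkylzinc reacts only at the C–I bond because oxidative addition to the hindered ortho C–Br bond is much slower.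

Step 9
Reactants: 12 3-{[4-(benzyloxy)-3-bromo-5-methoxyphenyl]methyl}cyclobutan-1-one
Product: 13 (4R)-4-{[4-(benzyloxy)-3-bromo-5-methoxyphenyl]methyl}oxolan-2-one
Conditions: Sc(OTf)3 (5 mol%), Feng-type chiral N,N′-dioxide (5 mol%), m-CPBA, EtOAc, −20 °C
Reagents that add atoms: m-chloroperbenzoic acid, OOC(=O)c1cccc(Cl)c1
Why: Catalytic enantioselective Baeyer–Villiger ring expansion (desymmetrisation of a 3-substituted cyclobutanone); the chiral Sc(III) complex selects which enantiotopic CH2 migrates in the Criegee intermediate, which sets C4 as R.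

Step 10
Reactants: 13 (4R)-4-{[4-(benzyloxy)-3-bromo-5-methoxyphenyl]methyl}oxolan-2-one; 7 1-(benzyloxy)-4-(bromomethyl)-2-methoxybenzene
Product: 15 (3R,4R)-3-{[4-(benzyloxy)-3-methoxyphenyl]methyl}-4-{[4-(benzyloxy)-3-bromo-5-methoxyphenyl]methyl}oxolan-2-one, via lithium enolate 14 (not isolated)
Conditions: LiHMDS, THF, −78 °C; 7, DMPU, −78 → −40 °C
Reagents that add atoms: none
Why: Lactone enolate alkylation occurs anti to the C4 benzyl group (substrate control), giving the 3,4-trans dibenzylbutyrolactone as in matairesinol syntheses.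

Step 11
Reactants: 16 trimethyl(prop-2-yn-1-yloxy)silane
Product: 18 (Z)-3-(trimethylsilyloxy)prop-1-enylboronic acid ester of cis-1,2-dimethylacenaphthylene-1,2-diol [alkenyl B(mac)], via catechol boronate 17 (not isolated)
Conditions: catecholborane, [Rh(cod)Cl]2 (1.5 mol%), P(i-Pr)3 (6 mol%), Et3N, cyclohexane, rt; then cis-1,2-dimethylacenaphthylene-1,2-diol, rt
Reagents that add atoms: catecholborane, B1Oc2ccccc2O1; cis-1,2-dimethylacenaphthylene-1,2-diol, C[C@]1(O)c2cccc3cccc(c23)[C@@]1(C)O
Why: Rh-vinylidene trans-hydroboration of the terminal alkyne gives the (Z)-alkenyl boronate, and diol exchange installs the hindered mac ligand, which is known to suppress direct Suzuki transmetalation of β-substituted alkenyl boronates.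

Step 12
Reactants: 15 (3R,4R)-3-{[4-(benzyloxy)-3-methoxyphenyl]methyl}-4-{[4-(benzyloxy)-3-bromo-5-methoxyphenyl]methyl}oxolan-2-one; 4 1-(benzyloxy)-4-iodo-2-methoxybenzene; 18 alkenyl B(mac)
Product: 22 (3R,4R)-4-({4-(benzyloxy)-3-[(1R,2R)-1-[4-(benzyloxy)-3-methoxyphenyl]-1,3-dihydroxypropan-2-yl]-5-methoxyphenyl}methyl)-3-{[4-(benzyloxy)-3-methoxyphenyl]methyl}oxolan-2-one, via aryllithium 19 (not isolated), via boron ate complex 20 (not isolated), via secondary boronate 21 (not isolated)
Conditions: 4, n-BuLi, Et2O, −78 °C; 18, −78 °C → rt; evaporate (removes n-BuI); Pd(OAc)2 (3 mol%), (Sp,Sp)-Mandyphos (3.6 mol%), NaOTf, 15, THF, 60 °C; then 3 M NaOH, 30% H2O2, 0 °C → rt; citric acid work-up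
Reagents that add atoms: hydrogen peroxide, OO
Why: Proposed new method: a diastereo- and enantioselective Pd-catalysed conjunctive cross-coupling in a substrate combination not yet demonstrated (a Z-configured, allylic-oxygenated alkenyl boron ate complex with an ortho-alkoxy aryl bromide that carries a lactone), in which the Pd(II)–aryl from oxidative addition of 15 binds the alkene of 20, the aryl group on boron undergoes an anti-periplanar 1,2-shift from B to the α-carbon as Pd bonds to the β-carbon, and stereoretentive reductive elimination forms the second aryl–C bond, so that net anti addition across the Z-alkene gives the anti (1R,2R) array with the face chosen by Mandyphos, after which stereoretentive C–B oxidation gives the carbinol, the TMS ether is lost in the basic work-up and mild acid re-closes any opened lactone; the closest known reaction is the Pd/Mandyphos conjunctive coupling of vinyl and (E)-β-alkyl alkenyl boron ate complexes with aryl triflates or halides.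

Step 13
Reactants: 22 tris-benzyl ether diol
Product: 23 (3R,4R)-4-({3-[(1R,2R)-1,3-dihydroxy-1-(4-hydroxy-3-methoxyphenyl)propan-2-yl]-4-hydroxy-5-methoxyphenyl}methyl)-3-[(4-hydroxy-3-methoxyphenyl)methyl]oxolan-2-one
Conditions: H2 (1 atm), 10% Pd/C, EtOAc–EtOH, rt
Reagents that add atoms: none
Why: Neutral hydrogenolysis cleaves the three aryl benzyl ethers quickly, while the secondary benzylic alcohol, the lactone and all four stereocentres are untouched under acid-free conditions.

**Compound list**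

1 | catechol | Oc1ccccc1O | starting material
2 | 2-methoxyphenol | COc1ccccc1O | intermediate
3 | 4-iodo-2-methoxyphenol | COc1cc(I)ccc1O | intermediate
4 | 1-(benzyloxy)-4-iodo-2-methoxybenzene | COc1cc(I)ccc1OCc1ccccc1 | intermediate
5 | [4-(benzyloxy)-3-methoxyphenyl]magnesium chloride | COc1cc([Mg]Cl)ccc1OCc1ccccc1 | intermediate (not isolated)
6 | [4-(benzyloxy)-3-methoxyphenyl]methanol | COc1cc(CO)ccc1OCc1ccccc1 | intermediate
7 | 1-(benzyloxy)-4-(bromomethyl)-2-methoxybenzene | COc1cc(CBr)ccc1OCc1ccccc1 | intermediate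
8 | 2-bromo-4-iodo-6-methoxyphenol | COc1cc(I)cc(Br)c1O | intermediate
9 | 2-(benzyloxy)-1-bromo-5-iodo-3-methoxybenzene | COc1cc(I)cc(Br)c1OCc1ccccc1 | intermediate
10 | 3-(bromomethyl)cyclobutan-1-one | O=C1CC(CBr)C1 | starting material
11 | [(3-oxocyclobutyl)methyl]zinc bromide | O=C1CC(C[Zn]Br)C1 | intermediate (not isolated)
12 | 3-{[4-(benzyloxy)-3-bromo-5-methoxyphenyl]methyl}cyclobutan-1-one | COc1cc(CC2CC(=O)C2)cc(Br)c1OCc1ccccc1 | intermediate
13 | (4R)-4-{[4-(benzyloxy)-3-bromo-5-methoxyphenyl]methyl}oxolan-2-one | COc1cc(C[C@H]2COC(=O)C2)cc(Br)c1OCc1ccccc1 | intermediate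
14 | lithium enolate of 13 (lithium 4-(arylmethyl)-4,5-dihydrofuran-2-olate, same C4 configuration) | COc1cc(C[C@H]2COC(O[Li])=C2)cc(Br)c1OCc1ccccc1 | intermediate (not isolated)
15 | (3R,4R)-3-{[4-(benzyloxy)-3-methoxyphenyl]methyl}-4-{[4-(benzyloxy)-3-bromo-5-methoxyphenyl]methyl}oxolan-2-one | COc1cc(C[C@H]2C(=O)OC[C@@H]2Cc2cc(OC)c(OCc3ccccc3)c(Br)c2)ccc1OCc1ccccc1 | intermediate
16 | trimethyl(prop-2-yn-1-yloxy)silane | C#CCO[Si](C)(C)C | starting material
17 | 2-[(Z)-3-(trimethylsilyloxy)prop-1-enyl]-1,3,2-benzodioxaborole | C[Si](C)(C)OC/C=C\B1Oc2ccccc2O1 | intermediate (not isolated)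
18 | (Z)-3-(trimethylsilyloxy)prop-1-enylboronic acid ester of cis-1,2-dimethylacenaphthylene-1,2-diol | C[Si](C)(C)OC/C=C\B1O[C@@]2(C)c3cccc4cccc(c34)[C@@]2(C)O1 | intermediate
19 | [4-(benzyloxy)-3-methoxyphenyl]lithium | COc1cc([Li])ccc1OCc1ccccc1 | intermediate (not isolated)
20 | lithium [4-(benzyloxy)-3-methoxyphenyl][(Z)-3-(trimethylsilyloxy)prop-1-enyl]B(mac) ate complex (configuration at boron not defined) | [Li+].COc1cc(ccc1OCc1ccccc1)[B-]1(/C=C\CO[Si](C)(C)C)O[C@@]2(C)c3cccc4cccc(c34)[C@@]2(C)O1 | intermediate (not isolated)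
21 | (3R,4R)-lactone carrying the (1R,2R)-1-aryl-1-[B(mac)]-3-(trimethylsilyloxy)propan-2-yl side chain | COc1cc(C[C@H]2C(=O)OC[C@@H]2Cc2cc(OC)c(OCc3ccccc3)c([C@H](CO[Si](C)(C)C)[C@@H](B3O[C@@]4(C)c5cccc6cccc(c56)[C@@]4(C)O3)c3ccc(OCc4ccccc4)c(OC)c3)c2)ccc1OCc1ccccc1 | intermediate (not isolated)
22 | (3R,4R)-4-({4-(benzyloxy)-3-[(1R,2R)-1-[4-(benzyloxy)-3-methoxyphenyl]-1,3-dihydroxypropan-2-yl]-5-methoxyphenyl}methyl)-3-{[4-(benzyloxy)-3-methoxyphenyl]methyl}oxolan-2-one | COc1cc(C[C@H]2C(=O)OC[C@@H]2Cc2cc(OC)c(OCc3ccccc3)c([C@H](CO)[C@@H](O)c3ccc(OCc4ccccc4)c(OC)c3)c2)ccc1OCc1ccccc1 | intermediate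
23 | (3R,4R)-4-({3-[(1R,2R)-1,3-dihydroxy-1-(4-hydroxy-3-methoxyphenyl)propan-2-yl]-4-hydroxy-5-methoxyphenyl}methyl)-3-[(4-hydroxy-3-methoxyphenyl)methyl]oxolan-2-one | COc1cc(C[C@H]2C(=O)OC[C@@H]2Cc2cc(OC)c(O)c([C@H](CO)[C@@H](O)c3ccc(O)c(OC)c3)c2)ccc1O | target

**Step count and risk**

Total steps: 13. Longest linear sequence: 9 (steps 1, 2, 6, 7, 8, 9, 10, 12, 13).

The three steps most likely to fail:

Step 12 (the proposed new coupling). The risks are direct Suzuki coupling of the ate complex, β-siloxy or β-hydride elimination from the alkyl–Pd intermediate, slow oxidative addition at the hindered C–Br bond, and untested facial control for a Z-alkenyl partner. The fallback uses known chemistry, sets out from 15 and comes back at 22. Propargyl alcohol is silylated (TBSCl, imidazole) to tert-butyldimethyl(prop-2-yn-1-yloxy)silane F1 and hydroborated (pinacolborane, cat. Cp2Zr(H)Cl) to the (E)-alkenyl pinacol boronate F2. Suzuki–Miyaura coupling of F2 with 15 (Pd(dppf)Cl2, K3PO4, dioxane–water) gives the (E)-cinnamyl silyl ether F3. Shi epoxidation (D-fructose-derived ketone, Oxone, buffered) gives the (2R,3R)-epoxy silyl ether F4. Methylaluminium bis(4-bromo-2,6-di-tert-butylphenoxide) in CH2Cl2 at −78 °C then effects the stereospecific semipinacol 1,2-shift of the siloxymethyl group, with inversion at the benzylic carbon, to the (R)-2-aryl-3-siloxypropanal F5. Felkin–Anh addition of Grignard 5 at −78 °C, where the aldehyde reacts before the lactone, gives the anti (1R,2R) alcohol F6, and TBAF releases 22.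

Step 9 (enantioselective Baeyer–Villiger oxidation). The enantioselectivity for a benzyl-substituted cyclobutanone may be only moderate, and the electron-rich arene is exposed to peracid. The fallback sets out from 9 and comes back at 13. Iodine–magnesium exchange on 9 (i-PrMgCl·LiCl), transmetalation to zinc (ZnCl2) and Pd(PPh3)4-catalysed coupling with 4-(bromomethyl)furan-2(5H)-one give the butenolide 4-{[4-(benzyloxy)-3-bromo-5-methoxyphenyl]methyl}furan-2(5H)-one F7. Copper hydride asymmetric conjugate reduction (Cu(OAc)2, p-tol-BINAP, PMHS, t-BuOH, toluene) then gives 13.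

Step 8 (Negishi coupling). Forming the alkylzinc next to a strained ketone may be inefficient, and some reaction at C–Br is possible. The fallback sets out from 9 and comes back at 12. Iodine–magnesium exchange on 9 and Cu-catalysed allylation with allyl bromide give the allylarene 5-allyl-2-(benzyloxy)-1-bromo-3-methoxybenzene F8. [2+2] cycloaddition with dichloroketene (Cl3CCOCl, Zn–Cu, Et2O) gives the 2,2-dichlorocyclobutanone F9, and Zn/AcOH dechlorination gives 12.

Further compounds
F1 | step 12 | tert-butyldimethyl(prop-2-yn-1-yloxy)silane | C#CCO[Si](C)(C)C(C)(C)C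
F2 | step 12 | tert-butyldimethyl{[(E)-3-(4,4,5,5-tetramethyl-1,3,2-dioxaborolan-2-yl)prop-2-en-1-yl]oxy}silane | CC(C)(C)[Si](C)(C)OC/C=C/B1OC(C)(C)C(C)(C)O1
F3 | step 12 | (3R,4R)-3-{[4-(benzyloxy)-3-methoxyphenyl]methyl}-4-({4-(benzyloxy)-3-[(E)-3-(tert-butyldimethylsilyloxy)prop-1-enyl]-5-methoxyphenyl}methyl)oxolan-2-one | COc1cc(C[C@H]2C(=O)OC[C@@H]2Cc2cc(OC)c(OCc3ccccc3)c(/C=C/CO[Si](C)(C)C(C)(C)C)c2)ccc1OCc1ccccc1
F4 | step 12 | (3R,4R)-lactone carrying the (2R,3R)-3-[(tert-butyldimethylsilyloxy)methyl]oxiran-2-yl group on the central ring | COc1cc(C[C@H]2C(=O)OC[C@@H]2Cc2cc(OC)c(OCc3ccccc3)c([C@H]3O[C@@H]3CO[Si](C)(C)C(C)(C)C)c2)ccc1OCc1ccccc1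
F5 | step 12 | (3R,4R)-lactone carrying the (2R)-1-(tert-butyldimethylsilyloxy)-3-oxopropan-2-yl group on the central ring | COc1cc(C[C@H]2C(=O)OC[C@@H]2Cc2cc(OC)c(OCc3ccccc3)c([C@H](CO[Si](C)(C)C(C)(C)C)C=O)c2)ccc1OCc1ccccc1
F6 | step 12 | 3-O-tert-butyldimethylsilyl ether of 22 | COc1cc(C[C@H]2C(=O)OC[C@@H]2Cc2cc(OC)c(OCc3ccccc3)c([C@H](CO[Si](C)(C)C(C)(C)C)[C@@H](O)c3ccc(OCc4ccccc4)c(OC)c3)c2)ccc1OCc1ccccc1
F7 | step 9 | 4-{[4-(benzyloxy)-3-bromo-5-methoxyphenyl]methyl}furan-2(5H)-one | COc1cc(CC2=CC(=O)OC2)cc(Br)c1OCc1ccccc1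
F8 | step 8 | 5-allyl-2-(benzyloxy)-1-bromo-3-methoxybenzene | C=CCc1cc(OC)c(OCc2ccccc2)c(Br)c1
F9 | step 8 | 3-{[4-(benzyloxy)-3-bromo-5-methoxyphenyl]methyl}-2,2-dichlorocyclobutan-1-one (racemic) | COc1cc(CC2CC(=O)C2(Cl)Cl)cc(Br)c1OCc1ccccc1
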